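**Retrosynthetic overview**
- The target 15 comes from its 4-O-benzyl ether 14. The erythro triol of 14 arises by anti opening (inversion at the benzylic carbon) of the trans-epoxy alcohol 12, which is made by organocatalytic epoxidation of the E-enal 10.
- Enal 10 comes from aryl bromide 7 and the C3 boronate 8 (Suzuki coupling); 7 comes from ester 6 by reduction.
- The trans-dihydrobenzofuran 6 comes from the (R)-flavanone 4 by oxidative ring contraction, a 1,2-shift of the ring A carbon that sets C3 trans to C2.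
- Flavanone 4 comes from the achiral 2'-hydroxychalcone 3 by a catalytic enantioselective oxa-Michael cyclisation (first stereocentre); 3 comes from 1 and 2.
- Ring order: rings A and B are bought intact; the pyranone ring is closed in step 2 and contracted to the dihydrofuran ring in step 3; the oxirane is made in step 6 and opened in step 7.

Assumption: 1, 2 and 8 are bought as catalogue compounds, and in the two catalyst-controlled steps the catalyst antipode that gives the drawn configuration is used (to be confirmed by experiment for the new step 2).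

**Route**

Step 1
Reactants: 1 1-(5-bromo-2-hydroxy-3-methoxyphenyl)ethan-1-one; 2 4-(benzyloxy)-3-methoxybenzaldehyde
Product: 3 (2E)-3-[4-(benzyloxy)-3-methoxyphenyl]-1-(5-bromo-2-hydroxy-3-methoxyphenyl)prop-2-en-1-one
Conditions: KOH (50 % aq.), EtOH, rt, 36 h; aq. HCl; recrystallised free of flavanone
Reagents that add atoms: none
Why: Claisen–Schmidt condensation (crossed aldol, then E1cB dehydration) of the methyl ketone with the non-enolisable aldehyde gives the E-enone, which the hydrogen-bonded 2'-OH keeps open as the chalcone.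

Step 2
Reactants: 3 (2E)-3-[4-(benzyloxy)-3-methoxyphenyl]-1-(5-bromo-2-hydroxy-3-methoxyphenyl)prop-2-en-1-one
Product: 4 (2R)-2-[4-(benzyloxy)-3-methoxyphenyl]-6-bromo-8-methoxy-2,3-dihydro-4H-chromen-4-one
Conditions: chiral IDPi Brønsted acid (BINOL-derived imidodiphosphorimidate, 3,3'-bis[3,5-bis(trifluoromethyl)phenyl] arms, N-triflyl core; 3 mol %), CHCl3, 4 Å MS, −30 °C, stopped near 80 % conversion, 3 recovered
Reagents that add atoms: none
Why: Proposed new method: a confined, strongly acidic IDPi protonates the enone oxygen of 3, so that the hydroxyallyl cation (stabilised by the 4-benzyloxy-3-methoxyphenyl group) sits as a contact ion pair inside the chiral anion, whose basic oxygen takes the phenol proton while the phenolic oxygen adds 6-endo to the Re face of C-β, setting C2 as R under catalyst control; the non-basic medium and low temperature keep the retro-oxa-Michael reaction slow, so the ee is kinetic; this enantioselective Brønsted-acid oxa-Michael cyclisation of an unactivated 2'-hydroxychalcone has not been shown, the closest known reaction types being IDPi-catalysed Nazarov cyclisation of simple divinyl ketones and intramolecular hydroalkoxylation, the chiral-phosphoric-acid aza-Michael cyclisation of 2'-aminochalcones, and the thiourea-catalysed oxa-Michael cyclisation of ester-activated chalcones.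

Step 3
Reactants: 4 (2R)-2-[4-(benzyloxy)-3-methoxyphenyl]-6-bromo-8-methoxy-2,3-dihydro-4H-chromen-4-one
Product: 6 methyl (2R,3R)-2-[4-(benzyloxy)-3-methoxyphenyl]-5-bromo-7-methoxy-2,3-dihydro-1-benzofuran-3-carboxylate, via methyl enol ether 5 (not isolated)
Conditions: PhI(OAc)2 (1.2 equiv), H2SO4 (cat.), HC(OMe)3, rt
Reagents that add atoms: trimethyl orthoformate, COC(OC)OC
Why: Known hypervalent-iodine oxidative ring contraction of flavanones (1,2-aryl shift): enol ether 5 is iodanylated at C3 anti to the C2 aryl group, and the ring A carbon C4a then migrates antiperiplanar from C4 to C3 with loss of PhI and inversion at C3, which sets C3 trans to the untouched C2 stereocentre (2R,3R) and leaves C4 as a dimethoxycarbenium ion that acetate demethylates to the methyl ester.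

Step 4
Reactants: 6 methyl (2R,3R)-2-[4-(benzyloxy)-3-methoxyphenyl]-5-bromo-7-methoxy-2,3-dihydro-1-benzofuran-3-carboxylate
Product: 7 [(2R,3S)-2-[4-(benzyloxy)-3-methoxyphenyl]-5-bromo-7-methoxy-2,3-dihydro-1-benzofuran-3-yl]methanol
Conditions: iBu2AlH (3 equiv), CH2Cl2, −78 → 0 °C
Reagents that add atoms: none
Why: Ester reduction by an aluminium hydride at low temperature without base leaves the α-stereocentre, the benzylic C2–O bond and the aryl bromide untouched; the label at C3 changes from R to S only because CH2OH ranks below C2 (same trans geometry).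

Step 5
Reactants: 7 [(2R,3S)-2-[4-(benzyloxy)-3-methoxyphenyl]-5-bromo-7-methoxy-2,3-dihydro-1-benzofuran-3-yl]methanol; 8 2-[(1E)-3,3-diethoxyprop-1-en-1-yl]-4,4,5,5-tetramethyl-1,3,2-dioxaborolane
Product: 10 (2E)-3-{(2R,3S)-2-[4-(benzyloxy)-3-methoxyphenyl]-3-(hydroxymethyl)-7-methoxy-2,3-dihydro-1-benzofuran-5-yl}prop-2-enal, via diethyl acetal 9 (not isolated)
Conditions: Pd(dppf)Cl2 (5 mol %), K2CO3, 1,4-dioxane/H2O, 85 °C; extractive work-up; then 1 M HCl (cat.), THF, rt
Reagents that add atoms: water, O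
Why: Suzuki–Miyaura coupling of the aryl bromide with the E-alkenylboronate keeps the alkene geometry and tolerates the free alcohol, and mild acid then unmasks the acetal to the E-enal without touching the stereocentres.

Step 6
Reactants: 10 (2E)-3-{(2R,3S)-2-[4-(benzyloxy)-3-methoxyphenyl]-3-(hydroxymethyl)-7-methoxy-2,3-dihydro-1-benzofuran-5-yl}prop-2-enal
Product: 12 [(2R,3R)-3-{(2R,3S)-2-[4-(benzyloxy)-3-methoxyphenyl]-3-(hydroxymethyl)-7-methoxy-2,3-dihydro-1-benzofuran-5-yl}oxiran-2-yl]methanol, via epoxy aldehyde 11 (not isolated)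
Conditions: (S)-2-{bis[3,5-bis(trifluoromethyl)phenyl](trimethylsilyloxy)methyl}pyrrolidine (10 mol %), 35 % aq. H2O2 (1.3 equiv), CH2Cl2, rt; then MeOH, NaBH4, 0 °C
Reagents that add atoms: hydrogen peroxide, OO
Why: Organocatalytic nucleophilic epoxidation of an enal through iminium and then enamine intermediates (diarylprolinol silyl ether catalysis): the bulky silyloxydiarylmethyl group shields one face of the E-iminium ion, H2O2 adds to the open face of C-β and the enamine closes the trans-epoxide, the S catalyst giving the (2S,3R) epoxy aldehyde (mirror image of the 2R,3S series known for the R catalyst) independently of the remote stereocentres, and NaBH4 reduces the aldehyde in the same flask before the labile epoxide can rearrange.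

Step 7
Reactants: 12 [(2R,3R)-3-{(2R,3S)-2-[4-(benzyloxy)-3-methoxyphenyl]-3-(hydroxymethyl)-7-methoxy-2,3-dihydro-1-benzofuran-5-yl}oxiran-2-yl]methanol
Product: 14 (1S,2R)-1-{(2R,3S)-2-[4-(benzyloxy)-3-methoxyphenyl]-3-(hydroxymethyl)-7-methoxy-2,3-dihydro-1-benzofuran-5-yl}propane-1,2,3-triol, via benzoate 13 (not isolated)
Conditions: PhCO2H (1.5 equiv), Ti(OiPr)4 (2 equiv), CH2Cl2, 0 °C → rt; aqueous work-up; then K2CO3 (cat.), MeOH, rt
Reagents that add atoms: benzoic acid, OC(=O)c1ccccc1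
Why: Titanium-mediated regioselective opening of a 2,3-epoxy alcohol by a carboxylic acid: the epoxy alcohol chelates titanium and benzoate attacks the benzylic C3 from the back side (inversion there, retention at C2), which turns the (2R,3R) trans-epoxide into the erythro (1S,2R) pattern, and base-catalysed methanolysis then removes the benzoyl group.

Step 8
Reactants: 14 (1S,2R)-1-{(2R,3S)-2-[4-(benzyloxy)-3-methoxyphenyl]-3-(hydroxymethyl)-7-methoxy-2,3-dihydro-1-benzofuran-5-yl}propane-1,2,3-triol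
Product: 15 (1S,2R)-1-[(2R,3S)-2-(4-hydroxy-3-methoxyphenyl)-3-(hydroxymethyl)-7-methoxy-2,3-dihydro-1-benzofuran-5-yl]propane-1,2,3-triol
Conditions: H2 (1 atm), Pd/C (10 % palladium on carbon), EtOAc/EtOH, rt
Reagents that add atoms: none
Why: Catalytic hydrogenolysis of the benzyl aryl ether under neutral conditions at 1 atm frees the phenol, while the secondary benzylic alcohol and the cyclic benzylic ether, which need acid or forcing conditions to cleave, and all four stereocentres stay intact.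

**Compound list**
1 | 1-(5-bromo-2-hydroxy-3-methoxyphenyl)ethan-1-one | CC(=O)c1cc(Br)cc(OC)c1O | starting material
2 | 4-(benzyloxy)-3-methoxybenzaldehyde | COc1cc(C=O)ccc1OCc1ccccc1 | starting material
3 | (2E)-3-[4-(benzyloxy)-3-methoxyphenyl]-1-(5-bromo-2-hydroxy-3-methoxyphenyl)prop-2-en-1-one | COc1cc(/C=C/C(=O)c2cc(Br)cc(OC)c2O)ccc1OCc1ccccc1 | intermediate
4 | (2R)-2-[4-(benzyloxy)-3-methoxyphenyl]-6-bromo-8-methoxy-2,3-dihydro-4H-chromen-4-one | COc1cc([C@@H]2Oc3c(OC)cc(Br)cc3C(=O)C2)ccc1OCc1ccccc1 | intermediate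
5 | (2R)-2-[4-(benzyloxy)-3-methoxyphenyl]-6-bromo-4,8-dimethoxy-2H-chromene | COc1cc([C@@H]2Oc3c(OC)cc(Br)cc3C(OC)=C2)ccc1OCc1ccccc1 | intermediate
6 | methyl (2R,3R)-2-[4-(benzyloxy)-3-methoxyphenyl]-5-bromo-7-methoxy-2,3-dihydro-1-benzofuran-3-carboxylate | COc1cc([C@@H]2Oc3c(OC)cc(Br)cc3[C@H]2C(=O)OC)ccc1OCc1ccccc1 | intermediate
7 | [(2R,3S)-2-[4-(benzyloxy)-3-methoxyphenyl]-5-bromo-7-methoxy-2,3-dihydro-1-benzofuran-3-yl]methanol | COc1cc([C@@H]2Oc3c(OC)cc(Br)cc3[C@H]2CO)ccc1OCc1ccccc1 | intermediate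
8 | 2-[(1E)-3,3-diethoxyprop-1-en-1-yl]-4,4,5,5-tetramethyl-1,3,2-dioxaborolane | CCOC(OCC)/C=C/B1OC(C)(C)C(C)(C)O1 | starting material
9 | [(2R,3S)-2-[4-(benzyloxy)-3-methoxyphenyl]-5-[(1E)-3,3-diethoxyprop-1-en-1-yl]-7-methoxy-2,3-dihydro-1-benzofuran-3-yl]methanol | COc1cc([C@@H]2Oc3c(OC)cc(/C=C/C(OCC)OCC)cc3[C@H]2CO)ccc1OCc1ccccc1 | intermediate
10 | (2E)-3-{(2R,3S)-2-[4-(benzyloxy)-3-methoxyphenyl]-3-(hydroxymethyl)-7-methoxy-2,3-dihydro-1-benzofuran-5-yl}prop-2-enal | COc1cc([C@@H]2Oc3c(OC)cc(/C=C/C=O)cc3[C@H]2CO)ccc1OCc1ccccc1 | intermediate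
11 | (2S,3R)-3-{(2R,3S)-2-[4-(benzyloxy)-3-methoxyphenyl]-3-(hydroxymethyl)-7-methoxy-2,3-dihydro-1-benzofuran-5-yl}oxirane-2-carbaldehyde | COc1cc([C@@H]2Oc3c(OC)cc([C@H]4O[C@@H]4C=O)cc3[C@H]2CO)ccc1OCc1ccccc1 | intermediate
12 | [(2R,3R)-3-{(2R,3S)-2-[4-(benzyloxy)-3-methoxyphenyl]-3-(hydroxymethyl)-7-methoxy-2,3-dihydro-1-benzofuran-5-yl}oxiran-2-yl]methanol | COc1cc([C@@H]2Oc3c(OC)cc([C@H]4O[C@@H]4CO)cc3[C@H]2CO)ccc1OCc1ccccc1 | intermediate
13 | (1S,2R)-1-{(2R,3S)-2-[4-(benzyloxy)-3-methoxyphenyl]-3-(hydroxymethyl)-7-methoxy-2,3-dihydro-1-benzofuran-5-yl}-2,3-dihydroxypropyl benzoate | COc1cc([C@@H]2Oc3c(OC)cc([C@H](OC(=O)c4ccccc4)[C@H](O)CO)cc3[C@H]2CO)ccc1OCc1ccccc1 | intermediate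
14 | (1S,2R)-1-{(2R,3S)-2-[4-(benzyloxy)-3-methoxyphenyl]-3-(hydroxymethyl)-7-methoxy-2,3-dihydro-1-benzofuran-5-yl}propane-1,2,3-triol | COc1cc([C@@H]2Oc3c(OC)cc([C@H](O)[C@H](O)CO)cc3[C@H]2CO)ccc1OCc1ccccc1 | intermediate
15 | (1S,2R)-1-[(2R,3S)-2-(4-hydroxy-3-methoxyphenyl)-3-(hydroxymethyl)-7-methoxy-2,3-dihydro-1-benzofuran-5-yl]propane-1,2,3-triol | COc1cc([C@@H]2Oc3c(OC)cc([C@H](O)[C@H](O)CO)cc3[C@H]2CO)ccc1O | target

**Step count and risks**
Total step count: 8. Longest linear sequence: 8 steps (1 → 3 → 4 → 6 → 7 → 10 → 12 → 14 → 15; 2 enters at step 1 and 8 at step 5).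

Three steps most likely to fail:

Step 2 (the new reaction). The acid may not turn over this hydrogen-bonded chalcone, or the ee may erode because chalcone and flavanone equilibrate. The fallback uses known chemistry, sets out from 1 and 2 and comes back to the route at 4. Compound 1 is C-acylated (LiN(SiMe3)2, Boc2O, THF, −78 °C → rt) to give tert-butyl 3-(5-bromo-2-hydroxy-3-methoxyphenyl)-3-oxopropanoate F1. Knoevenagel condensation of F1 with 2 (piperidine, AcOH, toluene, reflux) gives tert-butyl 3-[4-(benzyloxy)-3-methoxyphenyl]-2-(5-bromo-2-hydroxy-3-methoxybenzoyl)prop-2-enoate F2. A cinchona-alkaloid-derived bifunctional thiourea (10 mol %, toluene, −25 °C; quinine or quinidine series chosen for 2R) then closes this activated acceptor essentially irreversibly to tert-butyl (2R)-2-[4-(benzyloxy)-3-methoxyphenyl]-6-bromo-8-methoxy-4-oxo-3,4-dihydro-2H-chromene-3-carboxylate F3. TsOH (toluene, 80 °C) removes the tert-butyl ester with decarboxylation and gives 4.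

Step 3. The iodane may attack the electron-rich aryl rings, flavone or isoflavone may form instead, and C2 may partly ionise in the strong acid. The fallback separates oxidation from rearrangement; it sets out from 4 and comes back at 6. Compound 4 is brominated at C3 (CuBr2, EtOAc/CHCl3, reflux) to the trans bromo ketone (2S,3S)-2-[4-(benzyloxy)-3-methoxyphenyl]-3,6-dibromo-8-methoxy-2,3-dihydro-4H-chromen-4-one F4. This is ketalised (HC(OMe)3, MeOH, TsOH cat.) to (2S,3S)-2-[4-(benzyloxy)-3-methoxyphenyl]-3,6-dibromo-4,4,8-trimethoxy-3,4-dihydro-2H-chromene F5. AgBF4 (MeOH, 40 °C) then pulls off bromide, so the ring A carbon shifts from C4 to C3 antiperiplanar to the leaving group (the 1,2-aryl shift of α-halo ketals) and gives the same trans ester 6.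

Step 7. Partial loss of inversion at the electron-rich benzylic carbon would give the threo isomer. The fallback delivers the oxygen intramolecularly; it sets out from 12 and comes back at 14. Both primary alcohols of 12 are converted into tert-butyl carbonates (Boc2O, DMAP, CH2Cl2) to give [(2R,3R)-3-{(2R,3S)-2-[4-(benzyloxy)-3-methoxyphenyl]-3-({[(tert-butoxy)carbonyl]oxy}methyl)-7-methoxy-2,3-dihydro-1-benzofuran-5-yl}oxiran-2-yl]methyl tert-butyl carbonate F6. BF3·OEt2 (CH2Cl2, −40 °C) makes the neighbouring carbonate carbonyl oxygen open the epoxide 6-endo at the benzylic carbon. Both the back-side path and any cation-like path lead to the same diequatorial trans-4-aryl-5-hydroxy carbonate, tert-butyl {(2R,3S)-2-[4-(benzyloxy)-3-methoxyphenyl]-5-[(4S,5R)-5-hydroxy-2-oxo-1,3-dioxan-4-yl]-7-methoxy-2,3-dihydro-1-benzofuran-3-yl}methyl carbonate F7. NaOMe in MeOH cleaves both carbonates and gives 14.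

**Further compounds**
F1 | step 2 | tert-butyl 3-(5-bromo-2-hydroxy-3-methoxyphenyl)-3-oxopropanoate | CC(C)(C)OC(=O)CC(=O)c1cc(Br)cc(OC)c1O
F2 | step 2 | tert-butyl 3-[4-(benzyloxy)-3-methoxyphenyl]-2-(5-bromo-2-hydroxy-3-methoxybenzoyl)prop-2-enoate (E/Z mixture) | COc1cc(C=C(C(=O)OC(C)(C)C)C(=O)c2cc(Br)cc(OC)c2O)ccc1OCc1ccccc1
F3 | step 2 | tert-butyl (2R)-2-[4-(benzyloxy)-3-methoxyphenyl]-6-bromo-8-methoxy-4-oxo-3,4-dihydro-2H-chromene-3-carboxylate | COc1cc([C@@H]2Oc3c(OC)cc(Br)cc3C(=O)C2C(=O)OC(C)(C)C)ccc1OCc1ccccc1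
F4 | step 3 | (2S,3S)-2-[4-(benzyloxy)-3-methoxyphenyl]-3,6-dibromo-8-methoxy-2,3-dihydro-4H-chromen-4-one | COc1cc([C@@H]2Oc3c(OC)cc(Br)cc3C(=O)[C@H]2Br)ccc1OCc1ccccc1
F5 | step 3 | (2S,3S)-2-[4-(benzyloxy)-3-methoxyphenyl]-3,6-dibromo-4,4,8-trimethoxy-3,4-dihydro-2H-chromene | COc1cc([C@@H]2Oc3c(OC)cc(Br)cc3C(OC)(OC)[C@H]2Br)ccc1OCc1ccccc1
F6 | step 7 | [(2R,3R)-3-{(2R,3S)-2-[4-(benzyloxy)-3-methoxyphenyl]-3-({[(tert-butoxy)carbonyl]oxy}methyl)-7-methoxy-2,3-dihydro-1-benzofuran-5-yl}oxiran-2-yl]methyl tert-butyl carbonate | COc1cc([C@@H]2Oc3c(OC)cc([C@H]4O[C@@H]4COC(=O)OC(C)(C)C)cc3[C@H]2COC(=O)OC(C)(C)C)ccc1OCc1ccccc1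
F7 | step 7 | tert-butyl {(2R,3S)-2-[4-(benzyloxy)-3-methoxyphenyl]-5-[(4S,5R)-5-hydroxy-2-oxo-1,3-dioxan-4-yl]-7-methoxy-2,3-dihydro-1-benzofuran-3-yl}methyl carbonate | COc1cc([C@@H]2Oc3c(OC)cc([C@@H]4OC(=O)OC[C@H]4O)cc3[C@H]2COC(=O)OC(C)(C)C)ccc1OCc1ccccc1
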